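## Retrosynthetic overview

1. The target comes from a 3,9-bis-silyl 6,12-diol by acetylation at O12 and desilylation; C12–C13 and the C12 stereocentre come from a catalytic linear prenylboration of a lactol.
2. The seven-membered ring is formed last, by one-carbon ring expansion of a trans-hydrindan-10-one (1,2-shift of C8 in a diazoalkane homologation), followed by Rubottom oxidation (9-OH) and methylenation (C18).
3. The six-membered ring comes from an intramolecular Michael addition of a C10 methyl ketone to a butenolide (C7–C8); the resulting cis-fused O6–C12 lactone fixes C6/C7 and C11.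
4. The cyclopentane comes from (S)-4-silyloxycyclopentenone by conjugate vinylation–elimination (C1), then vinylogous Mukaiyama–Michael addition and α-methylenation (C5, C6, C17) and CBS reduction (C3).
5. Ring order: five-membered ring (starting material) → butenolide (temporary) → six-membered ring with cis-fused lactone → ring expansion to the seven-membered ring → lactone opened to the side chain.

Assumption: enantiopure (S)-4-(tert-butyldimethylsilyloxy)cyclopent-2-en-1-one (compound 1) is taken as a commercial starting material.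

Locants (dictyol numbering, used for all intermediates): C1–C5 is the five-membered ring (C1 and C5 are the fusion carbons, C3 is the carbinol, C4 bears methylidene C17). C6–C10 complete the seven-membered ring (C6 carbinol next to C5, C7 bears the side chain, C9 carbinol, C10 bears methylidene C18 and is bonded to C1). The side chain is C11(CH3 = C19)–C12(OAc)–C13–C14=C15(C16)(C20). The target is (1S,3R,5R,6S,7R,9S,11S,12S): H-1 and H-5 are trans, 6-OH and the side chain are cis, and the C11 methyl and 12-OAc are syn.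

## Route

Step 1
Reactants: 1 (S)-4-(tert-butyldimethylsilyloxy)cyclopent-2-en-1-one; 2 vinylmagnesium bromide
Product: 4 (R)-4-vinylcyclopent-2-en-1-one, via silyloxy ketone 3 (not isolated)
Conditions: CH2=CHMgBr (1.3 equiv), CuBr·SMe2 (10 mol%), THF, −78 °C; 1 M HCl quench; then p-TsOH·H2O (10 mol%), CH2Cl2, 23 °C
Reagents that add atoms: none
Why: Copper-catalysed 1,4-addition of the vinyl Grignard reagent occurs anti to the 4-silyloxy group, and acid-promoted β-elimination of the silanol (conjugate addition–elimination) then moves the enone, leaving C1 as the only stereocentre, set (R) by the anti addition.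

Step 2
Reactants: 5 3-methylfuran-2(5H)-one
Product: 6 tert-butyldimethyl[(3-methylfuran-2-yl)oxy]silane
Conditions: TBSOTf (1.1 equiv), Et3N (1.3 equiv), CH2Cl2, 0 °C
Reagents that add atoms: tert-butyldimethylsilyl trifluoromethanesulfonate, CC(C)(C)[Si](C)(C)OS(=O)(=O)C(F)(F)F
Why: Soft enolisation and O-silylation of the butenolide gives the aromatic 2-silyloxyfuran, the standard vinylogous Mukaiyama donor, and no stereocentre is involved.

Step 3
Reactants: 4 (R)-4-vinylcyclopent-2-en-1-one; 6 tert-butyldimethyl[(3-methylfuran-2-yl)oxy]silane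
Product: 10 (3R,4R)-2-methylidene-3-[(2S)-4-methyl-5-oxo-2,5-dihydrofuran-2-yl]-4-vinylcyclopentan-1-one, via enol silane 7 (not isolated), via Mannich base 8 (not isolated), via ammonium iodide 9 (not isolated)
Conditions: TBSOTf (10 mol%), CH2Cl2, −78 °C; then CH2=NMe2+ I− (1.5 equiv), MeCN, −78 → 23 °C; then MeI; then aq. NaHCO3, 23 °C
Reagents that add atoms: dimethylmethylideneammonium iodide (Eschenmoser's salt), C=[N+](C)C.[I-]
Why: Vinylogous Mukaiyama–Michael addition of the silyloxyfuran through its 5-position occurs anti to the C1 vinyl group (sets C5) and is expected to pass through an open antiperiplanar transition state with the furan C–H over the ring (sets C6, 5,6-anti), after which the regiodefined enol silane is aminomethylated (Mannich reaction) and the methiodide eliminated to give the C4=C17 exocyclic enone.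

Step 4
Reactants: 10 (3R,4R)-2-methylidene-3-[(2S)-4-methyl-5-oxo-2,5-dihydrofuran-2-yl]-4-vinylcyclopentan-1-one
Product: 11 (1R,3R,4R)-2-methylidene-3-[(2S)-4-methyl-5-oxo-2,5-dihydrofuran-2-yl]-4-vinylcyclopentan-1-ol
Conditions: (S)-2-methyl-CBS-oxazaborolidine (20 mol%), catecholborane (1.5 equiv), toluene, −78 °C; MeOH, then pH 7 buffer
Reagents that add atoms: none
Why: Corey–Bakshi–Shibata reduction is reagent-controlled, the (S)-oxazaborolidine treating the fully substituted alkenyl carbon C4 as the large group and delivering hydride 1,2 to give the (3R)-allylic alcohol, while butenolide and vinyl group are untouched at −78 °C.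

Step 5
Reactants: 11 (1R,3R,4R)-2-methylidene-3-[(2S)-4-methyl-5-oxo-2,5-dihydrofuran-2-yl]-4-vinylcyclopentan-1-ol
Product: 12 tert-butyldimethylsilyl ether of 11 (3-OTBS)
Conditions: TBSCl, imidazole, DMF, 23 °C
Reagents that add atoms: tert-butyldimethylsilyl chloride, CC(C)(C)[Si](C)(C)Cl
Why: Silylation masks the C3 hydroxyl, which is cis-1,3 to the vinyl group and would otherwise add to the palladium-activated alkene in the next step.

Step 6
Reactants: 12 tert-butyldimethylsilyl ether of 11 (3-OTBS)
Product: 13 1-[(1S,2R,4R)-4-(tert-butyldimethylsilyloxy)-3-methylidene-2-[(2S)-4-methyl-5-oxo-2,5-dihydrofuran-2-yl]cyclopentyl]ethan-1-one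
Conditions: PdCl2 (10 mol%), CuCl (1 equiv), O2 (1 atm), DMF–H2O (7:1), 23 °C
Reagents that add atoms: water, O
Why: Tsuji–Wacker oxidation converts only the monosubstituted alkene into the methyl ketone (Markovnikov hydroxypalladation, β-hydride elimination), because the 1,1-disubstituted alkene and the electron-poor butenolide alkene are inert.

Step 7
Reactants: 13 1-[(1S,2R,4R)-4-(tert-butyldimethylsilyloxy)-3-methylidene-2-[(2S)-4-methyl-5-oxo-2,5-dihydrofuran-2-yl]cyclopentyl]ethan-1-one
Product: 14 tricyclic keto lactone (1S,3R,5R,6S,7R,11S): trans-fused hydrindan-10-one (C8 bonded to C10; no C9 yet) with 3-OTBS; C4=C17 methylidene; cis-fused 6,12-olide bearing the C11 methyl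
Conditions: pyrrolidine (30 mol%), AcOH (30 mol%), CH2Cl2, 23 °C
Reagents that add atoms: none
Why: In this enamine-catalysed intramolecular Michael addition the methyl-side enamine of the C10 ketone adds 6-exo-trig to C7 of the butenolide, the C5–C6 tether forces a cis-fused lactone (sets C7), kinetic protonation of the lactone enol from the convex face places the C11 methyl on the concave face (sets 11S), and C1 is not touched, so the ring fusion stays trans.

Step 8
Reactants: 14 tricyclic keto lactone
Product: 17 (1S,3R,5R,6S,7R,9S,11S)-9-hydroxy-10-oxo hydroazulene lactone (trans-fused five-seven ring system; 3-OTBS; C4=C17; 6,12-olide), via trimethylsilyl enol ether 15 (not isolated), via silyloxy ketone 16 (not isolated)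
Conditions: Sc(OTf)3 (10 mol%), Me3SiCHN2 (1.5 equiv), toluene, −78 → 0 °C; then dimethyldioxirane (1.1 equiv), acetone–CH2Cl2, −78 °C; then PPTS, MeOH, 0 °C
Reagents that add atoms: (trimethylsilyl)diazomethane, C[Si](C)(C)C=[N+]=[N-]; dimethyldioxirane, CC1(C)OO1
Why: In this Lewis-acid-catalysed diazoalkane–carbonyl homologation the diazo carbon adds to the activated C10 ketone, the less substituted C8 undergoes the 1,2-shift with loss of N2 (six- to seven-membered ring expansion, inserting C9), 1,3-Brook shift gives the C9=C10 enol silane regiospecifically, and Rubottom oxidation takes place on the β face opposite the cis-fused lactone to set 9S.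

Step 9
Reactants: 17 9-hydroxy-10-oxo hydroazulene lactone
Product: 18 9-O-TBS ether of 17 (3,9-bis-OTBS 10-ketone)
Conditions: TBSOTf (1.3 equiv), 2,6-lutidine, CH2Cl2, −78 °C
Reagents that add atoms: tert-butyldimethylsilyl trifluoromethanesulfonate, CC(C)(C)[Si](C)(C)OS(=O)(=O)C(F)(F)F
Why: Low-temperature silylation of the only free hydroxyl protects the α-ketol against isomerisation and prepares for the later selective acetylation, with no stereocentre affected.

Step 10
Reactants: 18 3,9-bis-OTBS 10-ketone
Product: 19 bis-methylidene lactone (3,9-bis-OTBS; C4=C17 and C10=C18; 6,12-olide)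
Conditions: Zn, CH2Br2, TiCl4, THF–CH2Cl2, 0 → 23 °C
Reagents that add atoms: dibromomethane, BrCBr
Why: In the Takai–Lombardo methylenation the non-basic gem-dimetallic CH2 reagent methylenates the hindered, enolisable C10 ketone without epimerising C1 or C9 and does not react with the lactone.

Step 11
Reactants: 19 bis-methylidene lactone
Product: 20 lactol of 19 (C12 hemiacetal; anomer mixture)
Conditions: i-Bu2AlH (1.2 equiv), CH2Cl2, −78 °C; aq. potassium sodium tartrate
Reagents that add atoms: none
Why: i-Bu2AlH adds once to the lactone at −78 °C and the aluminium hemiacetal persists until work-up (partial reduction), the anomeric centre being of no consequence.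

Step 12
Reactants: 21 1-chloro-3-methylbut-2-ene (prenyl chloride)
Product: 23 2-(2-methylbut-3-en-2-yl)-4,4,5,5-tetramethyl-1,3,2-dioxaborolane, via prenylmagnesium chloride 22 (not isolated)
Conditions: Mg, THF, 0 °C; then 2-isopropoxy-4,4,5,5-tetramethyl-1,3,2-dioxaborolane, −78 → 0 °C
Reagents that add atoms: 2-isopropoxy-4,4,5,5-tetramethyl-1,3,2-dioxaborolane, CC(C)OB1OC(C)(C)C(C)(C)O1
Why: The allylic Grignard reagent attacks the borate through its more substituted γ-terminus (SE2′), giving the tertiary α,α-dimethylallyl boronate kinetically, and it is kept cold to avoid a 1,3-boron shift.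

Step 13
Reactants: 20 lactol of 19; 23 2-(2-methylbut-3-en-2-yl)-4,4,5,5-tetramethyl-1,3,2-dioxaborolane
Product: 24 (12S)-6,12-diol (3,9-bis-OTBS; prenyl side chain complete)
Conditions: (S)-3,3′-bis(2,4,6-triisopropylphenyl)-1,1′-binaphthyl-2,2′-diyl hydrogen phosphate (10 mol%), 23 (2 equiv), 4 Å molecular sieves, toluene, 0 → 23 °C; aq. NaHCO3
Reagents that add atoms: none
Why: Proposed new method: chiral-phosphoric-acid-catalysed linear prenylboration of a lactol, in which the open hydroxy-aldehyde tautomer of 20 reacts with the tertiary allylboronate through a closed six-membered chair transition state with C–C bond formation at the unsubstituted CH2 terminus (allylic transposition, hence only the linear prenyl carbinol), while the acid hydrogen-bonds to a pinacol oxygen and directs attack to the Si face of C12, the face also favoured by the Felkin–Anh model for C11, giving 12S with 11,12-syn; the (S)-acid is chosen by analogy with the face selectivity reported for chiral-phosphoric-acid-catalysed allylboration of aldehydes with allyl pinacolboronate, and the closest known reactions are that allylboration, the γ-selective addition of α-substituted allylboronates and the allylboration of lactols.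

Step 14
Reactants: 24 (12S)-6,12-diol
Product: 25 12-O-acetate of 24
Conditions: Ac2O (1.3 equiv), pyridine, CH2Cl2, 0 °C
Reagents that add atoms: acetic anhydride, CC(=O)OC(C)=O
Why: Acylation is faster at the side-chain C12 carbinol (one α-branch) than at the ring C6 carbinol, which is flanked by two methine carbons and screened by the C4 methylidene and the side chain, so limited Ac2O without DMAP gives the 12-monoacetate.

Step 15
Reactants: 25 12-O-acetate of 24
Product: 26 CNP0210891.2 (target)
Conditions: HF·pyridine, pyridine–THF, 0 → 23 °C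
Reagents that add atoms: none
Why: Fluoride cleaves both secondary silyl ethers under buffered, non-basic conditions, so the acetate neither hydrolyses nor migrates and the allylic alcohols do not ionise.

## Compound list

1 | (S)-4-(tert-butyldimethylsilyloxy)cyclopent-2-en-1-one | O=C1C=C[C@@H](O[Si](C)(C)C(C)(C)C)C1 | starting material
2 | vinylmagnesium bromide | C=C[Mg]Br | starting material
3 | (3R,4S)-4-(tert-butyldimethylsilyloxy)-3-vinylcyclopentan-1-one | O=C1C[C@H](C=C)[C@@H](O[Si](C)(C)C(C)(C)C)C1 | intermediate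
4 | (R)-4-vinylcyclopent-2-en-1-one | C=C[C@@H]1C=CC(=O)C1 | intermediate
5 | 3-methylfuran-2(5H)-one | CC1=CCOC1=O | starting material
6 | tert-butyldimethyl[(3-methylfuran-2-yl)oxy]silane | Cc1ccoc1O[Si](C)(C)C(C)(C)C | intermediate
7 | TBS enol ether (C3-OTBS, C3=C4) of the 1,4-adduct; C1, C5 and C6 configured as in 10 | CC(C)(C)[Si](C)(C)OC1=C[C@H]([C@H]2OC(=O)C(C)=C2)[C@@H](C=C)C1 | intermediate
8 | Mannich base: 2-[(dimethylamino)methyl] ketone (C4 epimers, centre left undefined; lost on elimination) | O=C1C[C@H](C=C)[C@@H]([C@H]2OC(=O)C(C)=C2)C1CN(C)C | intermediate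
9 | trimethylammonium iodide of 8 | O=C1C[C@H](C=C)[C@@H]([C@H]2OC(=O)C(C)=C2)C1C[N+](C)(C)C.[I-] | intermediate
10 | (3R,4R)-2-methylidene-3-[(2S)-4-methyl-5-oxo-2,5-dihydrofuran-2-yl]-4-vinylcyclopentan-1-one | C=C1[C@H]([C@H]2OC(=O)C(C)=C2)[C@@H](C=C)CC1=O | intermediate
11 | (1R,3R,4R)-2-methylidene-3-[(2S)-4-methyl-5-oxo-2,5-dihydrofuran-2-yl]-4-vinylcyclopentan-1-ol | C=C1[C@H]([C@H]2OC(=O)C(C)=C2)[C@@H](C=C)C[C@H]1O | intermediate
12 | tert-butyldimethylsilyl ether of 11 (3-OTBS) | C=C1[C@H]([C@H]2OC(=O)C(C)=C2)[C@@H](C=C)C[C@H]1O[Si](C)(C)C(C)(C)C | intermediate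
13 | 1-[(1S,2R,4R)-4-(tert-butyldimethylsilyloxy)-3-methylidene-2-[(2S)-4-methyl-5-oxo-2,5-dihydrofuran-2-yl]cyclopentyl]ethan-1-one | C=C1[C@H]([C@H]2OC(=O)C(C)=C2)[C@@H](C(C)=O)C[C@H]1O[Si](C)(C)C(C)(C)C | intermediate
14 | tricyclic keto lactone (1S,3R,5R,6S,7R,11S): trans-fused hydrindan-10-one, 3-OTBS, C4=C17, cis-fused 6,12-olide | C=C1[C@@H]2[C@H]3OC(=O)[C@@H](C)[C@H]3CC(=O)[C@H]2C[C@H]1O[Si](C)(C)C(C)(C)C | intermediate
15 | ring-expanded trimethylsilyl enol ether (C10-OTMS, C9=C10) | C=C1[C@@H]2[C@H]3OC(=O)[C@@H](C)[C@H]3CC=C(O[Si](C)(C)C)[C@H]2C[C@H]1O[Si](C)(C)C(C)(C)C | intermediate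
16 | (9S)-9-(trimethylsilyloxy)-10-ketone | C=C1[C@@H]2[C@H]3OC(=O)[C@@H](C)[C@H]3C[C@H](O[Si](C)(C)C)C(=O)[C@H]2C[C@H]1O[Si](C)(C)C(C)(C)C | intermediate
17 | (1S,3R,5R,6S,7R,9S,11S)-9-hydroxy-10-oxo hydroazulene lactone (3-OTBS, C4=C17, 6,12-olide) | C=C1[C@@H]2[C@H]3OC(=O)[C@@H](C)[C@H]3C[C@H](O)C(=O)[C@H]2C[C@H]1O[Si](C)(C)C(C)(C)C | intermediate
18 | 9-O-TBS ether of 17 (3,9-bis-OTBS 10-ketone) | C=C1[C@@H]2[C@H]3OC(=O)[C@@H](C)[C@H]3C[C@H](O[Si](C)(C)C(C)(C)C)C(=O)[C@H]2C[C@H]1O[Si](C)(C)C(C)(C)C | intermediate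
19 | bis-methylidene lactone (3,9-bis-OTBS, C4=C17, C10=C18, 6,12-olide) | C=C1[C@@H]2[C@H]3OC(=O)[C@@H](C)[C@H]3C[C@H](O[Si](C)(C)C(C)(C)C)C(=C)[C@H]2C[C@H]1O[Si](C)(C)C(C)(C)C | intermediate
20 | lactol of 19 (C12 hemiacetal, anomer mixture, C12 undefined) | C=C1[C@@H]2[C@H]3OC(O)[C@@H](C)[C@H]3C[C@H](O[Si](C)(C)C(C)(C)C)C(=C)[C@H]2C[C@H]1O[Si](C)(C)C(C)(C)C | intermediate
21 | 1-chloro-3-methylbut-2-ene (prenyl chloride) | CC(C)=CCCl | starting material
22 | prenylmagnesium chloride | CC(C)=CC[Mg]Cl | intermediate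
23 | 2-(2-methylbut-3-en-2-yl)-4,4,5,5-tetramethyl-1,3,2-dioxaborolane | C=CC(C)(C)B1OC(C)(C)C(C)(C)O1 | intermediate
24 | (1S,3R,5R,6S,7R,9S,11S,12S)-6,12-diol, 3,9-bis-OTBS, full side chain | C=C1[C@@H]2[C@@H](O)[C@@H]([C@H](C)[C@H](CC=C(C)C)O)C[C@H](O[Si](C)(C)C(C)(C)C)C(=C)[C@H]2C[C@H]1O[Si](C)(C)C(C)(C)C | intermediate
25 | 12-O-acetate of 24 | C=C1[C@@H]2[C@@H](O)[C@@H]([C@H](C)[C@H](CC=C(C)C)OC(C)=O)C[C@H](O[Si](C)(C)C(C)(C)C)C(=C)[C@H]2C[C@H]1O[Si](C)(C)C(C)(C)C | intermediate
26 | CNP0210891.2, (1S,3R,5R,6S,7R,9S,11S,12S)-12-acetoxy-3,6,9-trihydroxy-4(17),10(18),14-triene | C=C1[C@@H]2[C@@H](O)[C@@H]([C@H](C)[C@H](CC=C(C)C)OC(C)=O)C[C@H](O)C(=C)[C@H]2C[C@H]1O | target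

## Step count and risks

Total: 15 steps. Longest linear sequence: 13 steps (1, 3–11, 13–15); steps 2 and 12 make the reagents 6 and 23.

The three steps most likely to fail:

**Step 3 (vinylogous Michael/Mannich sequence).** The C6 configuration rests on a preference for the open antiperiplanar transition state, for which I have no direct precedent on this substrate, and trapping of the hindered enol silane may be slow. The fallback sets out from 4 and comes back at 10; it installs C17 first and forms C5–C6 through a closed transition state. A Morita–Baylis–Hillman reaction of 4 with aqueous formaldehyde (imidazole, THF–H2O) gives (R)-2-(hydroxymethyl)-4-vinylcyclopent-2-en-1-one F1. PBr3 (Et2O, 0 °C) converts it into (R)-2-(bromomethyl)-4-vinylcyclopent-2-en-1-one F2. Indium powder in THF–H2O then couples F2 with 5-hydroxy-3-methylfuran-2(5H)-one (CC1=CC(O)OC1=O, the ring form of (Z)-2-methyl-4-oxobut-2-enoic acid) in a Barbier allylation through C5. The chair transition state with the ring-fixed (E)-type γ-substituent gives the 5,6-anti adduct anti to the vinyl group, the double bond moves to C4=C17, and the γ-hydroxy acid lactonises to 10.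

**Step 13 (proposed new prenylboration).** The tertiary boronate is hindered, the aldehyde is mostly masked as the lactol, and face control by the acid on an α-branched aliphatic aldehyde is untested. The fallback uses known chemistry, sets out from 20 and comes back at 24. Brown allylation of 20 with (−)-B-allyldiisopinocampheylborane (Et2O, −78 °C, Si-face delivery matched with the Felkin–Anh preference) gives the (12S)-allyl carbinol F3. Cross-metathesis of F3 with 2-methylbut-2-ene (second-generation Grubbs catalyst, CH2Cl2, 40 °C) then gives 24; the two 1,1-disubstituted methylidenes do not take part.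

**Step 14 (selective acetylation).** Selectivity for O12 over O6 depends only on steric differences between two secondary alcohols. The fallback sets out from 19 and comes back at 26; it differentiates the two oxygens before C12 is built. Me(MeO)NH·HCl and AlMe3 (CH2Cl2, 0 → 23 °C) open the lactone to the 6-hydroxy Weinreb amide F4. TBSOTf and 2,6-lutidine give the 6-O-TBS Weinreb amide F5, and i-Bu2AlH (THF, −78 °C) gives the 6-O-TBS aldehyde F6. Prenylboration as in step 13 (or Brown allylation and cross-metathesis) gives the (12S)-carbinol F7, in which only O12 is free. Ac2O, DMAP and pyridine give the tris-TBS acetate F8, and HF·pyridine removes the three silyl groups to give 26.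

Further compounds
F1 | step 3 | (R)-2-(hydroxymethyl)-4-vinylcyclopent-2-en-1-one | C=C[C@@H]1C=C(CO)C(=O)C1
F2 | step 3 | (R)-2-(bromomethyl)-4-vinylcyclopent-2-en-1-one | C=C[C@@H]1C=C(CBr)C(=O)C1
F3 | step 13 | (12S)-allyl carbinol (6,12-diol, 3,9-bis-OTBS, CH2CH=CH2 in place of prenyl) | C=C1[C@@H]2[C@@H](O)[C@@H]([C@H](C)[C@H](CC=C)O)C[C@H](O[Si](C)(C)C(C)(C)C)C(=C)[C@H]2C[C@H]1O[Si](C)(C)C(C)(C)C
F4 | step 14 | 6-hydroxy Weinreb amide (C12 N-methoxy-N-methylamide, 3,9-bis-OTBS) | C=C1[C@@H]2[C@@H](O)[C@@H]([C@H](C)C(=O)N(C)OC)C[C@H](O[Si](C)(C)C(C)(C)C)C(=C)[C@H]2C[C@H]1O[Si](C)(C)C(C)(C)C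
F5 | step 14 | 6-O-TBS Weinreb amide (3,6,9-tris-OTBS) | C=C1[C@@H]2[C@@H](O[Si](C)(C)C(C)(C)C)[C@@H]([C@H](C)C(=O)N(C)OC)C[C@H](O[Si](C)(C)C(C)(C)C)C(=C)[C@H]2C[C@H]1O[Si](C)(C)C(C)(C)C
F6 | step 14 | 6-O-TBS aldehyde (C12 aldehyde, 3,6,9-tris-OTBS) | C=C1[C@@H]2[C@@H](O[Si](C)(C)C(C)(C)C)[C@@H]([C@H](C)C=O)C[C@H](O[Si](C)(C)C(C)(C)C)C(=C)[C@H]2C[C@H]1O[Si](C)(C)C(C)(C)C
F7 | step 14 | (12S)-carbinol (3,6,9-tris-OTBS, free 12-OH) | C=C1[C@@H]2[C@@H](O[Si](C)(C)C(C)(C)C)[C@@H]([C@H](C)[C@H](CC=C(C)C)O)C[C@H](O[Si](C)(C)C(C)(C)C)C(=C)[C@H]2C[C@H]1O[Si](C)(C)C(C)(C)C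
F8 | step 14 | tris-TBS acetate (3,6,9-tris-OTBS, 12-OAc) | C=C1[C@@H]2[C@@H](O[Si](C)(C)C(C)(C)C)[C@@H]([C@H](C)[C@H](CC=C(C)C)OC(C)=O)C[C@H](O[Si](C)(C)C(C)(C)C)C(=C)[C@H]2C[C@H]1O[Si](C)(C)C(C)(C)C
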